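The numbers in the tables stem from a simulated flask on assumed constants; scatter was added.

Follow the partner through these flasks: four charges of it against one fixed charge of starting material, with the catalyst unchanged.

the same everywhere: starting material 0.050 M; free catalyst 50 µM

| run | second substrate | partner | remark | time |
|---|---|---|---|---|
| summer | 0.075 M | 0.025 M | run made earlier |  |
| ash | 0.0500 M | 0.0250 M |  | 2.5 h |
| birch | 0.0500 M | 0.0500 M |  | 2.5 h |
| cedar | 0.0500 M | 0.100 M |  | 2.5 h |
| alder | 0.0500 M | 0.200 M |  | 2.5 h |

- summer (time / min: target / %, starting material / %): 1.50: 1.1, 98.8; 5.00: 2.9, 97.1; 8.00: 5.5, 95.0; 12.0: 7.2, 93.1; 20.0: 11.1, 89.7; 25.0: 12.6, 87.6; 30.0: 14.1, 84.9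

(readings scatter by 0.3 percentage points)

1. amount of target at the end, in percent of the starting material charged for ash, birch, cedar, alder, in this order
2. the course of these numbers from the first flask to the last (rises, then falls / rises all the way / falls, then rises / falls all the way / hardly changes)

- "hardly changes" means that all values lie within two and a half points (for a concentration: within two and a half percent of the largest)

In the summer run, target and starting material sum to 99.0% at 30.0 min, so the target forms about one for one from the starting material. No reading shows the partner, so the reckoning here assumes it is used one for one as well. The summer run has then used 28.2% of its partner.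

How far can ash go? Ash holds half as much partner as starting material, so partner is the limiting reagent and the ceiling is 50.0%.

How fast does it get there? If the rate is proportional to partner, the partner decays in a pseudo-first-order way, and the summer reading gives 1.05 h as the partner half-life, the time in which an intact catalyst halves the partner while starting material is at hand. The summer run carried more second substrate, and its effect cannot be read, so this stays a reading at that level. The 2.5 h of these flasks is 2.38 half-lives, which on this reckoning leaves 19.1% of the partner charged to ash and to birch. That gives ash 40.5% and birch 80.9%.

What happens once partner exceeds starting material? Cedar need lose half of its partner to match the starting material, which takes one half-life, well inside the time. This reckoning therefore puts cedar and alder near completion, as upper marks. It assumes the catalyst survives 1000 turnovers, while the summer run showed 141.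

The forecast gives 30%, 45%, 60% and 70%, with the course rises all the way, and warns: “There is only one partner level, so the partner order is really unknown”.

The flasks give 36.6%, 63.7%, 82.1% and 71.0%, so the course rises, then falls, turning at 0.11 M of partner.

    second substrate + free catalyst ⇌ catalyst intermediate B (K = 47.0 M⁻¹, k = 17200 M⁻¹ h⁻¹)
    partner + catalyst intermediate B → free catalyst + second product (k = 8180 M⁻¹ h⁻¹)
    partner + free catalyst → spent catalyst (k = 20.0 M⁻¹ h⁻¹)
    partner + catalyst intermediate A → free catalyst + target (k = 73100 M⁻¹ h⁻¹)
    starting material + free catalyst ⇌ catalyst intermediate A (K = 25.0 M⁻¹, k = 1.19 × 10⁵ M⁻¹ h⁻¹)

Alder ends with 99.4% of its catalyst spent, against 31.4% in birch. Counted in partner half-lives, alder's target stands at 68.2% after 1.19 of them and at 71.0% after 2.38.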